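The route rests on closing the cyclohexane-1,2-dione ring last, at the bond between the lactone α-carbon C14 and the ketone carbon C15. A macrocyclizing Diels–Alder reaction of a 4-alkyl-5-methylenefuranone first builds cyclohexene, spiro-butenolide and 11-membered carbocycle together. The precursor of the key step is this tricycle, carrying an N-methoxy-N-methylamide arm on C17. Base removes a proton from the butenolide γ-methylene C18, and the dienolate α-carbon C14 acylates the amide, forming ring C14–C15–C16–C17–C18–C19 as a fused ene-dicarbonyl in one operation. The step exploits the vinylogous acidity of C18–H and the 1,6-relationship of C14 and the amide carbonyl. Face-selective conjugate reduction, C14 methylation and oxidation at C16 finish the target.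

Key step: step 17

Numbering used below (atoms of the target): C2(H)(CH3)–C3H2–C4H2–C5H2–C6H–C7H=C8(CO2H)–C9H(CH3)–C10H2–C11. C11 is the spiro carbon, bonded to C6, C10, O12 and C19. The lactone is O12–C13(=O)–C14(CH3)–C19H–C11. The dione ring is C14–C15(=O)–C16(=O)–C17H–C18H2–C19. C17–C20H(CH3)–C21H2–C2 completes the 11-membered ring C2–C3–C4–C5–C6–C11–C19–C18–C17–C20–C21. Target configuration: 2R,6S,9S,11R,14R,17R,19R,20R.

Assumptions:
- The alkaloid pseudoenantiomer in step 1 is the one that gives the (2S,4R) half-ester 2; the sense of induction is to be established on the first run.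
- Compound 27 is an inconsequential mixture of epimers at C11.
- Compound 32 is drawn as its cis-fused keto form.

Step 1
Reactants: 1 meso-2,4-dimethylglutaric anhydride
Product: 2 (2S,4R)-5-methoxy-2,4-dimethyl-5-oxopentanoic acid
Conditions: MeOH (10 equiv), (DHQ)2AQN or (DHQD)2AQN (10 mol %; pseudoenantiomer selected to give 2), Et2O, −40 °C
Reagents that add atoms: methanol, CO
Why: Alkaloid-catalysed enantioselective methanolysis (desymmetrization of a meso anhydride) opens one of the two enantiotopic carbonyl groups and so fixes the syn-dimethyl pair C20/C2 in absolute terms.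

Step 2
Reactants: 2 (2S,4R)-5-methoxy-2,4-dimethyl-5-oxopentanoic acid
Product: 3 methyl (2R,4S)-5-hydroxy-2,4-dimethylpentanoate
Conditions: BH3·SMe2, THF, 0 °C; MeOH quench
Reagents that add atoms: none
Why: Acid-selective borane reduction converts the carboxylic acid into the primary alcohol in the presence of the methyl ester, and no stereocentre is touched.

Step 3
Reactants: 3 methyl (2R,4S)-5-hydroxy-2,4-dimethylpentanoate; 4 (4-bromobut-1-yn-1-yl)trimethylsilane
Product: 7 methyl (2R,4R)-2,4-dimethyl-9-(trimethylsilyl)non-8-ynoate, via triflate 5 (not isolated), via Grignard reagent 6 (not isolated)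
Conditions: 3, Tf2O, 2,6-lutidine, CH2Cl2, −78 °C; transferred cold onto 6 (from 4, Mg, THF; 3 equiv) and CuBr·SMe2 (10 mol %), THF, −78 to −20 °C
Reagents that add atoms: none
Why: Copper-catalysed sp3–sp3 cross-coupling of a primary alkyl triflate with a Grignard reagent is fast at low temperature, so the C3–C4 bond should form without attack on the α-branched methyl ester.

Step 4
Reactants: 8 (S)-4-benzyl-3-(chloroacetyl)oxazolidin-2-one
Product: 9 diethyl {2-[(S)-4-benzyl-2-oxooxazolidin-3-yl]-2-oxoethyl}phosphonate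
Conditions: P(OEt)3, NaI (10 mol %), toluene, 110 °C
Reagents that add atoms: triethyl phosphite, CCOP(OCC)OCC
Why: Michaelis–Arbuzov reaction of the activated α-halo imide gives the phosphonate needed for the olefination.

Step 5
Reactants: 7 methyl (2R,4R)-2,4-dimethyl-9-(trimethylsilyl)non-8-ynoate; 9 diethyl {2-[(S)-4-benzyl-2-oxooxazolidin-3-yl]-2-oxoethyl}phosphonate
Product: 11 (S)-4-benzyl-3-[(2E,4R,6R)-4,6-dimethyl-11-(trimethylsilyl)undec-2-en-10-ynoyl]oxazolidin-2-one, via aldehyde 10 (not isolated)
Conditions: 7, i-Bu2AlH (1.1 equiv), CH2Cl2, −78 °C; then sodium salt of 9 (NaH, THF), −78 °C to rt; potassium sodium tartrate work-up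
Reagents that add atoms: none
Why: Partial reduction stops at the aluminium hemiacetal, and Horner–Wadsworth–Emmons olefination of the aldehyde released in situ should give the (E)-enoyl imide without isolating the epimerizable α-methyl aldehyde.

Step 6
Reactants: 11 (S)-4-benzyl-3-[(2E,4R,6R)-4,6-dimethyl-11-(trimethylsilyl)undec-2-en-10-ynoyl]oxazolidin-2-one
Product: 12 (S)-4-benzyl-3-[(3R,4R,6R)-3-ethenyl-4,6-dimethyl-11-(trimethylsilyl)undec-10-ynoyl]oxazolidin-2-one
Conditions: CH2=CHMgBr (3 equiv), CuBr·SMe2 (1.5 equiv), THF/Me2S, −78 to −20 °C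
Reagents that add atoms: vinylmagnesium bromide, C=C[Mg]Br
Why: Auxiliary-controlled conjugate addition of the vinylcopper reagent to the magnesium-chelated s-cis N-enoyl oxazolidinone should occur on the face opposite the benzyl group and set C17, overriding the weak bias of the γ-methyl centre.

Step 7
Reactants: 12 (S)-4-benzyl-3-[(3R,4R,6R)-3-ethenyl-4,6-dimethyl-11-(trimethylsilyl)undec-10-ynoyl]oxazolidin-2-one
Product: 15 (S)-4-[(2R,4R)-4-methylnon-8-yn-2-yl]dihydrofuran-2(3H)-one, via formyl imide 13 (not isolated), via silylated lactone 14 (not isolated)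
Conditions: O3, CH2Cl2/MeOH, −78 °C; NaBH4, −78 to 0 °C; then K2CO3, MeOH, rt; dilute HCl work-up
Reagents that add atoms: ozone, [O-][O+]=O
Why: Ozonolysis cleaves the terminal alkene much faster than the silylalkyne, borohydride reduces the aldehyde, the γ-alkoxide lactonizes onto the imide with release of the auxiliary, and carbonate in methanol removes the alkynyl silyl group (ozonolysis, reduction, lactonization, protodesilylation), leaving C17 untouched.

Step 8
Reactants: 15 (S)-4-[(2R,4R)-4-methylnon-8-yn-2-yl]dihydrofuran-2(3H)-one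
Product: 16 (S)-4-[(2R,4R,8E)-9-iodo-4-methylnon-8-en-2-yl]dihydrofuran-2(3H)-one
Conditions: Cp2Zr(H)Cl (1.3 equiv), THF, rt; then I2, 0 °C
Reagents that add atoms: iodine, II
Why: Hydrozirconation of the terminal alkyne (syn, metal at the terminal carbon, faster than attack on the lactone) followed by iodinolysis with retention should give the (E)-vinyl iodide.

Step 9
Reactants: 17 tert-butyl but-2-ynoate
Product: 18 tert-butyl (E)-2-(tributylstannyl)but-2-enoate
Conditions: Bu3SnH, Pd(PPh3)4 (2 mol %), THF, rt
Reagents that add atoms: tributyltin hydride, CCCC[SnH](CCCC)CCCC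
Why: Palladium-catalysed syn-hydrostannation of the ynoate places tin α to the ester, so the methyl group ends up cis to the ester, as the later diene requires.

Step 10
Reactants: 16 (S)-4-[(2R,4R,8E)-9-iodo-4-methylnon-8-en-2-yl]dihydrofuran-2(3H)-one; 18 tert-butyl (E)-2-(tributylstannyl)but-2-enoate
Product: 19 tert-butyl (2Z,3E,8R,10R)-2-ethylidene-8-methyl-10-[(S)-5-oxotetrahydrofuran-3-yl]undec-3-enoate
Conditions: Pd2(dba)3 (5 mol %), AsPh3, CuI, DMF, rt to 40 °C
Reagents that add atoms: none
Why: Stille coupling assisted by CuI joins the two sp2 carbons with retention of both alkene geometries, giving the 2-alkoxycarbonyl diene with the C5 chain and the C9 methyl both on the outside.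

Step 11
Reactants: 19 tert-butyl (2Z,3E,8R,10R)-2-ethylidene-8-methyl-10-[(S)-5-oxotetrahydrofuran-3-yl]undec-3-enoate
Product: 20 tert-butyl (2Z,3E,8R,10R,11S)-2-ethylidene-11-(hydroxymethyl)-13-[methoxy(methyl)amino]-8,10-dimethyl-13-oxotridec-3-enoate
Conditions: MeNH(OMe)·HCl, AlMe3, CH2Cl2, 0 °C to rt; potassium sodium tartrate work-up
Reagents that add atoms: N,O-dimethylhydroxylamine hydrochloride, CNOC.Cl
Why: Aluminium-amide aminolysis opens the γ-lactone to the γ-hydroxy N-methoxy-N-methylamide, while the hindered conjugated tert-butyl ester should not react.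

Step 12
Reactants: 20 tert-butyl (2Z,3E,8R,10R,11S)-2-ethylidene-11-(hydroxymethyl)-13-[methoxy(methyl)amino]-8,10-dimethyl-13-oxotridec-3-enoate
Product: 21 tert-butyl (2Z,3E,8R,10R,11S)-2-ethylidene-11-(iodomethyl)-13-[methoxy(methyl)amino]-8,10-dimethyl-13-oxotridec-3-enoate
Conditions: I2, PPh3, imidazole, CH2Cl2, 0 °C
Reagents that add atoms: iodine, II
Why: Appel-type iodination converts the primary alcohol into the iodide by SN2 displacement at CH2, with no stereocentre involved.

Step 13
Reactants: 22 tetronic acid (4-hydroxyfuran-2(5H)-one)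
Product: 23 5-oxo-2,5-dihydrofuran-3-yl trifluoromethanesulfonate
Conditions: Tf2O, i-Pr2NEt, CH2Cl2, −78 °C
Reagents that add atoms: trifluoromethanesulfonic anhydride, O=S(=O)(OS(=O)(=O)C(F)(F)F)C(F)(F)F
Why: O-Sulfonylation of the vinylogous acid gives the enol triflate that serves as the sp2 coupling partner.

Step 14
Reactants: 21 tert-butyl (2Z,3E,8R,10R,11S)-2-ethylidene-11-(iodomethyl)-13-[methoxy(methyl)amino]-8,10-dimethyl-13-oxotridec-3-enoate; 23 5-oxo-2,5-dihydrofuran-3-yl trifluoromethanesulfonate
Product: 25 tert-butyl (2Z,3E,8R,10R,11S)-2-ethylidene-13-[methoxy(methyl)amino]-8,10-dimethyl-13-oxo-11-[(5-oxo-2,5-dihydrofuran-3-yl)methyl]tridec-3-enoate, via alkylzinc iodide 24 (not isolated)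
Conditions: 21, Zn dust, LiCl, THF, 40 °C; then 23, Pd(OAc)2 (5 mol %), SPhos (10 mol %), THF, rt
Reagents that add atoms: none
Why: Zinc insertion into the primary C–I bond and Negishi sp3–sp2 coupling with the enol triflate form the C18–C19 bond, and the organozinc tolerates the amide and both esters.

Step 15
Reactants: 25 tert-butyl (2Z,3E,8R,10R,11S)-2-ethylidene-13-[methoxy(methyl)amino]-8,10-dimethyl-13-oxo-11-[(5-oxo-2,5-dihydrofuran-3-yl)methyl]tridec-3-enoate
Product: 27 tert-butyl (2Z,3E,8R,10R,11S)-11-({2-[(dimethylamino)methyl]-5-oxo-2,5-dihydrofuran-3-yl}methyl)-2-ethylidene-13-[methoxy(methyl)amino]-8,10-dimethyl-13-oxotridec-3-enoate, via silyloxyfuran 26 (not isolated)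
Conditions: i-Pr3SiOTf, Et3N, CH2Cl2, 0 °C; then dimethylmethylideneammonium iodide, rt
Reagents that add atoms: dimethylmethylideneammonium iodide, C=[N+](C)C.[I-]
Why: Soft enolization gives the 2-silyloxyfuran, which undergoes a vinylogous Mannich reaction with the iminium salt at the free furan α-position C11; the new centre there is lost again in step 16.

Step 16
Reactants: 27 tert-butyl (2Z,3E,8R,10R,11S)-11-({2-[(dimethylamino)methyl]-5-oxo-2,5-dihydrofuran-3-yl}methyl)-2-ethylidene-13-[methoxy(methyl)amino]-8,10-dimethyl-13-oxotridec-3-enoate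
Product: 30 tert-butyl ester of the spirobutenolide macrocycle (C14H=C19; C17 bears CH2C(O)N(OMe)Me; 2R,6S,9S,11R,17S,20R), via ammonium iodide 28 (not isolated), via methylenefuranone 29 (not isolated)
Conditions: MeI, MeCN, rt; evaporate; NaHCO3, BHT, toluene (1 mM), 60 then 110 °C
Reagents that add atoms: none
Why: Quaternization and E1cB loss of trimethylamine unveil the 5-methylenefuranone, whose exocyclic alkene should add to the tethered (E,E)-configured diene in an intramolecular Diels–Alder reaction of the spirotetronate type: the tether fixes the regiochemistry (C11–C6 and C10–C9), suprafacial addition puts the C5 chain and the C9 methyl cis, the tether-bearing C19 sits exo so that O12 is cis to C5, and the diene face is chosen by the C17, C20 and C2 centres, which keep their substituents outside the forming 11-membered ring.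

Step 17
Reactants: 30 tert-butyl ester of the spirobutenolide macrocycle (2R,6S,9S,11R,17S,20R)
Product: 31 tert-butyl ester of the tetracyclic ene-dicarbonyl (C14=C19; C15=O; C16H2; 2R,6S,9S,11R,17S,20R)
Conditions: LiN(SiMe3)2 (1.1 equiv), THF, −78 to −20 °C; aq. NH4Cl
Reagents that add atoms: none
Why: LiN(SiMe3)2 removes a proton from C18, the γ-position of the butenolide and the most acidic C–H in 30; the lithium dienolate attacks the N-methoxy-N-methylamide carbonyl C15 through its α-carbon C14 to give a chelated tetrahedral intermediate that collapses to the ketone only on work-up, where the β,γ-unsaturated β-keto lactone tautomerizes to the conjugated ene-dicarbonyl 31. The closest known reactions are the Dieckmann/Claisen acylation of ester and lactone dienolates at the α-carbon and the acylation of enolates by N-methoxy-N-methylamides. Ring C14–C15–C16–C17–C18–C19 closes in the 6-(enolexo)-exo-trig mode; attack through the γ-carbon C18 would give a four-membered ring, so α-regiochemistry is enforced. No stereocentre is created (C14 and C19 are sp2 in 31 and are set in step 18), while the fixed C17 configuration places the amide arm on the lactone face that leads to the cis-bridged skeleton. The step needs deprotonation at C18 rather than at C16 (amide α-position) or C6 (γ to the tert-butyl ester, whose anion would expel the lactone carboxylate); this is secured by the several pKa units that favour the butenolide γ-position, by using only 1.1 equiv of a hindered amide base at low temperature, and by the chelate, which consumes the base equivalent and blocks retro-Claisen cleavage.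

Step 18
Reactants: 31 tert-butyl ester of the tetracyclic ene-dicarbonyl (2R,6S,9S,11R,17S,20R)
Product: 33 tert-butyl ester of the 16-deoxo target (C14–CH3; C15=O; C16H2; 2R,6S,9S,11R,14R,17S,19R,20R), via keto lactone 32 (not isolated)
Conditions: [(Ph3P)CuH]6 (0.4 equiv), H2O (2 equiv), toluene, rt; then Cs2CO3, MeI, DMF, rt
Reagents that add atoms: iodomethane, CI
Why: Conjugate reduction with the copper hydride should deliver hydride to C19 of the doubly activated alkene from the face remote from the macrocyclic bridge (the tert-butyl enoate is singly activated, α-branched and far slower), and the β-keto lactone enolate is then C-methylated on the same open face, which for this fused enolate can only give the cis ring junction, so C19 and the quaternary C14 are both set (reductive alkylation).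

Step 19
Reactants: 33 tert-butyl ester of the 16-deoxo target (2R,6S,9S,11R,14R,17S,19R,20R)
Product: 34 tert-butyl ester of the target (2R,6S,9S,11R,14R,17R,19R,20R)
Conditions: SeO2 (1.5 equiv), 1,4-dioxane/H2O (20:1), 90 °C
Reagents that add atoms: selenium dioxide, O=[Se]=O
Why: Riley oxidation: the C15 ketone can enolize only toward C16 because C14 is quaternary, so SeO2 should turn this methylene into the second carbonyl, while C17 keeps the configuration that the cis-1,3 bridge demands.

Step 20
Reactants: 34 tert-butyl ester of the target (2R,6S,9S,11R,14R,17R,19R,20R)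
Product: 35 target acid CNP0115928.1
Conditions: CF3CO2H, CH2Cl2, 0 °C to rt
Reagents that add atoms: none
Why: Acid-mediated E1 cleavage of the tert-butyl ester (loss of isobutene) frees the acid without touching the lactone, the 1,2-dione or any stereocentre.

Compound list

1 | meso-2,4-dimethylglutaric anhydride | C[C@H]1C[C@@H](C)C(=O)OC1=O | starting material
2 | (2S,4R)-5-methoxy-2,4-dimethyl-5-oxopentanoic acid | COC(=O)[C@H](C)C[C@H](C)C(=O)O | intermediate
3 | methyl (2R,4S)-5-hydroxy-2,4-dimethylpentanoate | COC(=O)[C@H](C)C[C@H](C)CO | intermediate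
4 | (4-bromobut-1-yn-1-yl)trimethylsilane | C[Si](C)(C)C#CCCBr | starting material
5 | methyl (2R,4S)-2,4-dimethyl-5-(trifluoromethylsulfonyloxy)pentanoate | COC(=O)[C@H](C)C[C@H](C)COS(=O)(=O)C(F)(F)F | intermediate (not isolated)
6 | [4-(trimethylsilyl)but-3-yn-1-yl]magnesium bromide | C[Si](C)(C)C#CCC[Mg]Br | intermediate (not isolated)
7 | methyl (2R,4R)-2,4-dimethyl-9-(trimethylsilyl)non-8-ynoate | COC(=O)[C@H](C)C[C@H](C)CCCC#C[Si](C)(C)C | intermediate
8 | (S)-4-benzyl-3-(chloroacetyl)oxazolidin-2-one | O=C(CCl)N1[C@@H](Cc2ccccc2)COC1=O | starting material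
9 | diethyl {2-[(S)-4-benzyl-2-oxooxazolidin-3-yl]-2-oxoethyl}phosphonate | CCOP(=O)(OCC)CC(=O)N1[C@@H](Cc2ccccc2)COC1=O | intermediate
10 | (2R,4R)-2,4-dimethyl-9-(trimethylsilyl)non-8-ynal | O=C[C@H](C)C[C@H](C)CCCC#C[Si](C)(C)C | intermediate (not isolated)
11 | (S)-4-benzyl-3-[(2E,4R,6R)-4,6-dimethyl-11-(trimethylsilyl)undec-2-en-10-ynoyl]oxazolidin-2-one | O=C(/C=C/[C@H](C)C[C@H](C)CCCC#C[Si](C)(C)C)N1[C@@H](Cc2ccccc2)COC1=O | intermediate
12 | (S)-4-benzyl-3-[(3R,4R,6R)-3-ethenyl-4,6-dimethyl-11-(trimethylsilyl)undec-10-ynoyl]oxazolidin-2-one | O=C(C[C@H](C=C)[C@H](C)C[C@H](C)CCCC#C[Si](C)(C)C)N1[C@@H](Cc2ccccc2)COC1=O | intermediate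
13 | (S)-4-benzyl-3-[(3S,4R,6R)-3-formyl-4,6-dimethyl-11-(trimethylsilyl)undec-10-ynoyl]oxazolidin-2-one | O=C(C[C@H](C=O)[C@H](C)C[C@H](C)CCCC#C[Si](C)(C)C)N1[C@@H](Cc2ccccc2)COC1=O | intermediate (not isolated)
14 | (S)-4-[(2R,4R)-4-methyl-9-(trimethylsilyl)non-8-yn-2-yl]dihydrofuran-2(3H)-one | O=C1C[C@H](CO1)[C@H](C)C[C@H](C)CCCC#C[Si](C)(C)C | intermediate (not isolated)
15 | (S)-4-[(2R,4R)-4-methylnon-8-yn-2-yl]dihydrofuran-2(3H)-one | O=C1C[C@H](CO1)[C@H](C)C[C@H](C)CCCC#C | intermediate
16 | (S)-4-[(2R,4R,8E)-9-iodo-4-methylnon-8-en-2-yl]dihydrofuran-2(3H)-one | O=C1C[C@H](CO1)[C@H](C)C[C@H](C)CCC/C=C/I | intermediate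
17 | tert-butyl but-2-ynoate | CC#CC(=O)OC(C)(C)C | starting material
18 | tert-butyl (E)-2-(tributylstannyl)but-2-enoate | C/C=C(\C(=O)OC(C)(C)C)[Sn](CCCC)(CCCC)CCCC | intermediate
19 | tert-butyl (2Z,3E,8R,10R)-2-ethylidene-8-methyl-10-[(S)-5-oxotetrahydrofuran-3-yl]undec-3-enoate | O=C1C[C@H](CO1)[C@H](C)C[C@H](C)CCC/C=C/C(C(=O)OC(C)(C)C)=C/C | intermediate
20 | tert-butyl (2Z,3E,8R,10R,11S)-2-ethylidene-11-(hydroxymethyl)-13-[methoxy(methyl)amino]-8,10-dimethyl-13-oxotridec-3-enoate | CON(C)C(=O)C[C@H](CO)[C@H](C)C[C@H](C)CCC/C=C/C(C(=O)OC(C)(C)C)=C/C | intermediate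
21 | tert-butyl (2Z,3E,8R,10R,11S)-2-ethylidene-11-(iodomethyl)-13-[methoxy(methyl)amino]-8,10-dimethyl-13-oxotridec-3-enoate | CON(C)C(=O)C[C@H](CI)[C@H](C)C[C@H](C)CCC/C=C/C(C(=O)OC(C)(C)C)=C/C | intermediate
22 | tetronic acid (4-hydroxyfuran-2(5H)-one) | O=C1OCC(O)=C1 | starting material
23 | 5-oxo-2,5-dihydrofuran-3-yl trifluoromethanesulfonate | O=C1OCC(OS(=O)(=O)C(F)(F)F)=C1 | intermediate
24 | alkylzinc iodide derived from 21 (C18–ZnI) | CON(C)C(=O)C[C@H](C[Zn]I)[C@H](C)C[C@H](C)CCC/C=C/C(C(=O)OC(C)(C)C)=C/C | intermediate (not isolated)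
25 | tert-butyl (2Z,3E,8R,10R,11S)-2-ethylidene-13-[methoxy(methyl)amino]-8,10-dimethyl-13-oxo-11-[(5-oxo-2,5-dihydrofuran-3-yl)methyl]tridec-3-enoate | CON(C)C(=O)C[C@H](CC1=CC(=O)OC1)[C@H](C)C[C@H](C)CCC/C=C/C(C(=O)OC(C)(C)C)=C/C | intermediate
26 | 2-(triisopropylsilyloxy)furan derived from 25 (chain at furan C4) | CON(C)C(=O)C[C@H](Cc1coc(O[Si](C(C)C)(C(C)C)C(C)C)c1)[C@H](C)C[C@H](C)CCC/C=C/C(C(=O)OC(C)(C)C)=C/C | intermediate (not isolated)
27 | tert-butyl (2Z,3E,8R,10R,11S)-11-({2-[(dimethylamino)methyl]-5-oxo-2,5-dihydrofuran-3-yl}methyl)-2-ethylidene-13-[methoxy(methyl)amino]-8,10-dimethyl-13-oxotridec-3-enoate (epimers at the furanone C2, i.e. C11) | CON(C)C(=O)C[C@H](CC1=CC(=O)OC1CN(C)C)[C@H](C)C[C@H](C)CCC/C=C/C(C(=O)OC(C)(C)C)=C/C | intermediate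
28 | trimethylammonium iodide of 27 | CON(C)C(=O)C[C@H](CC1=CC(=O)OC1C[N+](C)(C)C)[C@H](C)C[C@H](C)CCC/C=C/C(C(=O)OC(C)(C)C)=C/C.[I-] | intermediate (not isolated)
29 | tert-butyl (2Z,3E,8R,10R,11S)-2-ethylidene-13-[methoxy(methyl)amino]-8,10-dimethyl-11-[(2-methylidene-5-oxo-2,5-dihydrofuran-3-yl)methyl]-13-oxotridec-3-enoate | CON(C)C(=O)C[C@H](CC1=CC(=O)OC1=C)[C@H](C)C[C@H](C)CCC/C=C/C(C(=O)OC(C)(C)C)=C/C | intermediate (not isolated)
30 | tert-butyl ester of the spirobutenolide macrocycle: cyclohexene, 11-membered ring and butenolide (C14H=C19) in place, C17 bears CH2C(O)N(OMe)Me; 2R,6S,9S,11R,17S,20R | C[C@@H]1CCC[C@H]2C=C(C(=O)OC(C)(C)C)[C@@H](C)C[C@@]23OC(=O)C=C3C[C@@H](CC(=O)N(C)OC)[C@H](C)C1 | intermediate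
31 | tert-butyl ester of the tetracyclic ene-dicarbonyl: C14=C19, C15=O, C16H2; 2R,6S,9S,11R,17S,20R | C[C@@H]1CCC[C@H]2C=C(C(=O)OC(C)(C)C)[C@@H](C)C[C@@]23OC(=O)C4=C3C[C@@H](CC4=O)[C@H](C)C1 | intermediate
32 | tert-butyl ester of the cis-fused β-keto lactone: C14–H, C19–H, C15=O, C16H2; 2R,6S,9S,11R,14R,17S,19R,20R | C[C@@H]1CCC[C@H]2C=C(C(=O)OC(C)(C)C)[C@@H](C)C[C@@]23OC(=O)[C@H]2C(=O)C[C@H](C[C@H]23)[C@H](C)C1 | intermediate (not isolated)
33 | tert-butyl ester of the 16-deoxo target: C14–CH3, C15=O, C16H2; 2R,6S,9S,11R,14R,17S,19R,20R | C[C@@H]1CCC[C@H]2C=C(C(=O)OC(C)(C)C)[C@@H](C)C[C@@]23OC(=O)[C@@]2(C)C(=O)C[C@H](C[C@H]23)[C@H](C)C1 | intermediate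
34 | tert-butyl ester of the target; 2R,6S,9S,11R,14R,17R,19R,20R | C[C@@H]1CCC[C@H]2C=C(C(=O)OC(C)(C)C)[C@@H](C)C[C@@]23OC(=O)[C@@]2(C)C(=O)C(=O)[C@H](C[C@H]23)[C@H](C)C1 | intermediate
35 | target acid CNP0115928.1; 2R,6S,9S,11R,14R,17R,19R,20R | C[C@@H]1CCC[C@H]2C=C(C(=O)O)[C@@H](C)C[C@@]23OC(=O)[C@@]2(C)C(=O)C(=O)[C@H](C[C@H]23)[C@H](C)C1 | target

Total step count: 20. Longest linear sequence: 17 steps (steps 1, 2, 3, 5, 6, 7, 8, 10, 11, 12, 14, 15, 16, 17, 18, 19, 20). Steps 4, 9 and 13 are side branches.

Steps most likely to fail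

1. Step 16 (elimination and macrocyclizing Diels–Alder). The transient 5-methylenefuranone may oligomerize faster than it cyclizes through the 11-membered transition state. The cycloaddition may also discriminate poorly between the two diene faces or between exo and endo placement of the tether, since control by the remote C17, C20 and C2 centres is not assured. The fallback sets out from 21 and 23 and comes back at 30; it separates cycloaddition and macrocyclization. Triflate 23 is taken through the chemistry of steps 15 and 16 without the chain. i-Pr3SiOTf and Et3N give 5-(triisopropylsilyloxy)furan-3-yl triflate F1. Dimethylmethylideneammonium iodide gives the Mannich base 2-[(dimethylamino)methyl]-5-oxo-2,5-dihydrofuran-3-yl triflate F2. MeI gives the trimethylammonium iodide F3, and NaHCO3 then gives 2-methylidene-5-oxo-2,5-dihydrofuran-3-yl triflate F4. An excess of F4 and the dienyl iodide 21 should undergo an intermolecular Diels–Alder reaction (toluene, 80 °C, BHT) to the spiro adduct F5, whose diastereomers (ring stereotriad against the chain centres) are separated by chromatography. Zinc insertion into the primary iodide (Zn, LiCl, THF) gives the alkylzinc iodide F6. Intramolecular Negishi coupling with the enol triflate (Pd(OAc)2, SPhos, high dilution) then closes the 11-membered ring at C18–C19 to give 30.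

2. Step 17 (key ring closure). Deprotonation may stray to C16 or to C6, the latter followed by β-elimination of the lactone carboxylate, or the dienolate may fail to reach the amide carbonyl for conformational reasons. The fallback sets out from 30 and comes back at 32; the C14 nucleophile is made by conjugate reduction instead of deprotonation and the ring is closed by an aldol reaction. Cp2Zr(H)Cl reduces the N-methoxy-N-methylamide of 30 to the aldehyde F7. [(Ph3P)CuH]6 in toluene then effects a reductive aldol cyclization: hydride adds to C19 of the butenolide from the open face and the copper enolate at C14 adds to the aldehyde, giving the cis-fused β-hydroxy lactone F8 (epimers at C15). Oxidation with 1,1,1-triacetoxy-1,1-dihydro-1,2-benziodoxol-3(1H)-one gives the β-keto lactone 32, which is methylated as in the second stage of step 18 to rejoin the route at 33.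

3. Step 18 (reductive methylation). Hydride transfer to the fully substituted C19 next to the spiro centre may be slow, which would let 1,2-reduction at C15, attack on the wrong face or O-methylation intervene. The fallback sets out from 31 and comes back at 33; it replaces hydride addition by single-electron reduction and separates the two operations. SmI2 (2.5 equiv) in THF/MeOH at −78 °C should reduce only the doubly activated alkene, with protonation at C19 from the open face. Compound 32 is then isolated and C-methylated separately (MeI, K2CO3, acetone) to give 33. No new compound arises.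

Further compounds

F1 | step 16 | 5-(triisopropylsilyloxy)furan-3-yl trifluoromethanesulfonate | CC(C)[Si](Oc1cc(OS(=O)(=O)C(F)(F)F)co1)(C(C)C)C(C)C
F2 | step 16 | 2-[(dimethylamino)methyl]-5-oxo-2,5-dihydrofuran-3-yl trifluoromethanesulfonate (racemic) | CN(C)CC1OC(=O)C=C1OS(=O)(=O)C(F)(F)F
F3 | step 16 | trimethyl{[5-oxo-3-(trifluoromethylsulfonyloxy)-2,5-dihydrofuran-2-yl]methyl}ammonium iodide | C[N+](C)(C)CC1OC(=O)C=C1OS(=O)(=O)C(F)(F)F.[I-]
F4 | step 16 | 2-methylidene-5-oxo-2,5-dihydrofuran-3-yl trifluoromethanesulfonate | C=C1OC(=O)C=C1OS(=O)(=O)C(F)(F)F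
F5 | step 16 | intermolecular Diels–Alder adduct: cyclohexene spiro-fused at C11 to the 4-(triflyloxy)butenolide, C6 carrying the open chain with the C18 iodide (6S,9S,11R; chain as in 21) | CON(C)C(=O)C[C@H](CI)[C@H](C)C[C@H](C)CCC[C@H]1C=C(C(=O)OC(C)(C)C)[C@@H](C)C[C@@]12OC(=O)C=C2OS(=O)(=O)C(F)(F)F
F6 | step 16 | alkylzinc iodide derived from F5 (C18–ZnI) | CON(C)C(=O)C[C@H](C[Zn]I)[C@H](C)C[C@H](C)CCC[C@H]1C=C(C(=O)OC(C)(C)C)[C@@H](C)C[C@@]12OC(=O)C=C2OS(=O)(=O)C(F)(F)F
F7 | step 17 | aldehyde from 30 (C17 bears CH2CHO; otherwise as 30) | C[C@@H]1CCC[C@H]2C=C(C(=O)OC(C)(C)C)[C@@H](C)C[C@@]23OC(=O)C=C3C[C@@H](CC=O)[C@H](C)C1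
F8 | step 17 | cis-fused β-hydroxy lactone (C14–H, C19–H, C15–OH as epimers; otherwise as 32) | C[C@@H]1CCC[C@H]2C=C(C(=O)OC(C)(C)C)[C@@H](C)C[C@@]23OC(=O)[C@H]2C(O)C[C@H](C[C@H]23)[C@H](C)C1
F0 | step 18 | none | none
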